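**Plan**
- Retrosynthetic cuts: the two acetate C–O bonds (C2, C15); the C9–C11 bond, with C9–H traced back to a C9 ketone; the C2–O and C3–O bonds back to a C2=C3 alkene; the C6 methylene back to a C6 ketone; finally C1–C10 and C4–C5 in one [4+2] step.
- Enabling feature: ring B carries methyl groups on C8 and on the quaternary fusion carbon C10, on either side of C9, and ring A carries the C4 gem-dimethyl group next to C5. This pattern is 2,6-dimethylbenzoquinone (all of ring B, both methyls, carbonyls at C6 and C9) plus 4-methylpenta-1,3-diene (C1–C4).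
- Forward order: ring B comes preformed in the quinone and ring A is closed by the cycloaddition. C5 is then inverted, the C6 oxygen removed, and C2=C3 dihydroxylated and masked. A separately made C6 alkyl iodide is joined at C9, the C9 oxygen is replaced by hydrogen, and deprotection and diacetylation finish the route.
- Stereochemistry: C10 from a chiral boron Lewis acid; C5 by epimerisation next to the C6 ketone; C2 and C3 by OsO4 attack anti to the two axial methyl groups; C9 by organolithium addition anti to the C10 methyl followed by palladium–formate hydrogenolysis with inversion; the E alkene by syn carboalumination.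

Key step: step 1

Remark on numbering: labdane numbering is used for all bicyclic compounds; "syn" and "anti" refer to the face of the bicycle relative to the C10 methyl group.
Assumption: the (S)-configured oxazaborolidinium ion is taken to give the (8aR) adduct, following the usual binding model (α-C–H···O contact, one face covered by an aryl group). If the sense were opposite, the (R)-catalyst would be used.

**Step 1**
Reactants: 1 2,6-dimethyl-1,4-benzoquinone; 2 4-methylpenta-1,3-diene
Product: 3 cis-fused cycloadduct (4aS,8aR)-2,5,5,8a-tetramethyl-4a,5,8,8a-tetrahydronaphthalene-1,4-dione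
Conditions: (S)-3,3-diphenyl-1-(2-methylphenyl)tetrahydro-1H,3H-pyrrolo[1,2-c][1,3,2]oxazaborole (24 mol%, pre-formed from (S)-α,α-diphenylprolinol and tris(2-methylphenyl)boroxine) + (CF3SO2)2NH (20 mol%), 2 (5 equiv), CH2Cl2, −40 → −20 °C, 48 h; pH 7 buffer
Reagents that add atoms: none
Why: The N-protonated oxazaborolidine binds the quinone carbonyl that is flanked by two C–H groups (the future C6=O) and so activates one of the two equivalent methyl-bearing C=C bonds for a concerted, asynchronous, suprafacial Diels–Alder addition of the s-cis diene, the closest known reaction type being the oxazaborolidinium-catalysed enantioselective Diels–Alder reaction of 2,6-disubstituted benzoquinones with simple dienes. Ring A is closed as a cyclohexene by forming C1–C10 and C4–C5 together in a six-membered pericyclic transition state. C10 is set by the catalyst, whose aryl group covers one face of the bound quinone, and C5 is set by the suprafacial course, which necessarily puts H-5 syn to CH3-10 (cis fusion, corrected in step 2). The required regiochemistry (CH2 terminus to the methyl-bearing carbon, CMe2 terminus to the CH carbon) follows from the larger HOMO coefficient and smaller size of the unsubstituted diene terminus meeting the β-carbon of the activated enone, and it avoids two adjacent quaternary carbons. The weak point is the Z-methyl group of 2, which disfavours the s-cis conformer, so a cationic Lewis acid, excess diene, a slight excess of boron over acid and long reaction time are used to gain rate without acid-induced oligomerisation of the diene.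

**Step 2**
Reactants: 3 cis-fused cycloadduct
Product: 4 trans-fused ene-dione (4aR,8aR)-2,5,5,8a-tetramethyl-4a,5,8,8a-tetrahydronaphthalene-1,4-dione
Conditions: 1,8-diazabicyclo[5.4.0]undec-7-ene (DBU, 0.2 equiv), CH2Cl2, 23 °C; chromatography, recovered 3 resubmitted
Reagents that add atoms: none
Why: Base-mediated epimerisation through the C5 enolate of the C6 ketone (C10 is quaternary, so neither aromatisation nor loss of the C10 configuration is possible) should, under thermodynamic control, place H-5 anti to CH3-10 as in other angular-methyl ene-dione cycloadducts.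

**Step 3**
Reactants: 4 trans-fused ene-dione
Product: 5 hydroxy enone (C9 ketone; C7=C8; 6-OH syn to CH3-10)
Conditions: NaBH4 (1.0 equiv), CeCl3·7H2O (1.1 equiv), MeOH/CH2Cl2, −78 °C
Reagents that add atoms: none
Why: Luche 1,2-reduction should take place at the C6 carbonyl, whose neighbour C5 is a CH group whereas C9 lies between the quaternary C10 and the methyl-bearing C8, with hydride entering anti to the axial C10 and C4 methyl groups; after this step H-5 can no longer epimerise, and the new C6 centre is removed again in step 5.

**Step 4**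
Reactants: 5 hydroxy enone
Product: 6 acetoxy enone (6-OAc syn to CH3-10)
Conditions: Ac2O, 4-(dimethylamino)pyridine, Et3N, CH2Cl2, 23 → 40 °C
Reagents that add atoms: acetic anhydride CC(=O)OC(C)=O
Why: Acylation under nucleophilic catalysis by 4-(dimethylamino)pyridine turns the hindered pseudo-axial allylic hydroxyl into a leaving group for the reductive cleavage.

**Step 5**
Reactants: 6 acetoxy enone
Product: 8 trans-fused enone (C9 ketone; C7=C8; C6 methylene; C2=C3), via deconjugated enone 7 (not isolated)
Conditions: SmI2 (2.5 equiv), THF/MeOH, −78 °C; then DBU (0.5 equiv), 23 °C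
Reagents that add atoms: none
Why: Samarium diiodide reduction of a γ-acyloxy enone (the vinylogous form of α-acyloxy ketone cleavage) expels acetate from C6 after two single-electron transfers, methanol protonates the samarium dienolate mainly at C8, and DBU returns the C6=C7 bond of 7 to conjugation, which also erases the C8 centre.

**Step 6**
Reactants: 8 trans-fused enone
Product: 9 enone diol (2-OH and 3-OH cis to each other and anti to CH3-10)
Conditions: OsO4 (2 mol%), N-methylmorpholine N-oxide (1.5 equiv), acetone/H2O, 23 °C
Reagents that add atoms: osmium tetroxide O=[Os](=O)(=O)=O (oxygen carrier); N-methylmorpholine N-oxide C[N+]1([O-])CCOCC1 and water O (ultimate oxygen sources)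
Why: Upjohn dihydroxylation adds suprafacially to the isolated C2=C3 bond rather than to the electron-poor enone bond C7=C8, and from the face anti to the axial C10 methyl and the pseudo-axial C4 methyl, which sets C2 and C3 together.

**Step 7**
Reactants: 9 enone diol
Product: 10 acetonide enone (2,3-O-isopropylidene derivative of 9)
Conditions: Me2C(OMe)2, pyridinium p-toluenesulfonate (cat.), CH2Cl2, 23 °C
Reagents that add atoms: 2,2-dimethoxypropane COC(C)(C)OC
Why: Acid-catalysed transacetalisation gives the five-membered isopropylidene acetal of the cis-diol, which masks both hydroxyls against the organolithium, chloroformate and palladium steps.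

**Step 8**
Reactants: 11 but-3-yn-1-ol
Product: 12 PMB ether 1-[(but-3-yn-1-yloxy)methyl]-4-methoxybenzene
Conditions: NaH, 4-MeOC6H4CH2Cl, Bu4NI (cat.), THF, 0 → 23 °C
Reagents that add atoms: 4-methoxybenzyl chloride COc1ccc(CCl)cc1
Why: Williamson ether synthesis on the primary alkoxide gives an ether that tolerates trimethylaluminium and can later be removed oxidatively beside a silyl ether.

**Step 9**
Reactants: 12 PMB ether
Product: 15 allylic alcohol (E)-5-[(4-methoxyphenyl)methoxy]-3-methylpent-2-en-1-ol, via alkenylalane 13 (not isolated), via lithium alanate 14 (not isolated)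
Conditions: Me3Al (2.5 equiv), Cp2ZrCl2 (0.25 equiv), CH2Cl2, 0 → 23 °C; volatiles removed; n-BuLi, THF/hexane, −78 °C; (CH2O)n, −78 → 23 °C; aq. Rochelle salt
Reagents that add atoms: trimethylaluminium C[Al](C)C; paraformaldehyde as formaldehyde C=O
Why: Negishi zirconium-catalysed carboalumination adds CH3 and Al syn across the terminal alkyne with methyl on the internal carbon, which fixes the E geometry of C13=C14, and the alkenyl alanate then adds to formaldehyde with retention.

**Step 10**
Reactants: 15 allylic alcohol
Product: 16 silyl PMB diether tert-butyl{[(E)-5-[(4-methoxyphenyl)methoxy]-3-methylpent-2-en-1-yl]oxy}dimethylsilane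
Conditions: TBSCl, imidazole, CH2Cl2, 23 °C
Reagents that add atoms: tert-butyldimethylsilyl chloride CC(C)(C)[Si](C)(C)Cl
Why: Imidazole-promoted silylation protects the C15 oxygen as an ether that survives organolithium and palladium–formate chemistry and is not an allylic leaving group.

**Step 11**
Reactants: 16 silyl PMB diether
Product: 17 homoallylic alcohol (E)-5-[(tert-butyldimethylsilyl)oxy]-3-methylpent-3-en-1-ol
Conditions: DDQ, CH2Cl2/pH 7 buffer, 0 °C
Reagents that add atoms: none
Why: Oxidative PMB cleavage (hydride abstraction from the electron-rich benzylic position by DDQ, then hydrolysis of the oxocarbenium ion) frees the homoallylic hydroxyl and leaves the allylic silyl ether in place.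

**Step 12**
Reactants: 17 homoallylic alcohol
Product: 18 iodide tert-butyl{[(E)-5-iodo-3-methylpent-2-en-1-yl]oxy}dimethylsilane
Conditions: I2, PPh3, imidazole, CH2Cl2, 0 °C
Reagents that add atoms: iodine II
Why: Appel-type iodination displaces the alkoxyphosphonium ion by iodide in an SN2 step under buffered conditions that spare the silyl ether.

**Step 13**
Reactants: 18 iodide; 10 acetonide enone
Product: 21 tertiary allylic methyl carbonate (9-OCO2Me syn to CH3-10; side chain anti), via alkyllithium 19 (not isolated), via lithium alkoxide 20 (not isolated)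
Conditions: 18 (1.4 equiv), t-BuLi (2.8 equiv), Et2O/pentane, −78 °C; 10 in Et2O, −78 → −40 °C; ClCO2Me, THF, −78 → 23 °C
Reagents that add atoms: methyl chloroformate COC(=O)Cl
Why: Iodine–lithium exchange gives the primary alkyllithium, which adds 1,2 to the enone carbonyl C9 from the face anti to the axial C10 methyl (so that the new C9–O bond is syn to CH3-10), and the tertiary lithium alkoxide is O-acylated in the same flask.

**Step 14**
Reactants: 21 tertiary allylic methyl carbonate
Product: 22 protected labdadiene (C7=C8; H-9 anti and side chain syn to CH3-10; 2,3-acetonide; 15-OTBS)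
Conditions: Pd(OAc)2 (5 mol%), PBu3 (5 mol%), HCO2H (3 equiv), Et3N (3 equiv), THF, 40 °C
Reagents that add atoms: none
Why: In this Tsuji–Mandai formate hydrogenolysis zerovalent palladium ionises the allylic carbonate with inversion (palladium anti to the leaving group and hence anti to CH3-10), formate gives a palladium hydride after loss of CO2, and the hydride is delivered from palladium to the more substituted allyl terminus C9, which keeps the C7=C8 bond and sets C9.

**Step 15**
Reactants: 22 protected labdadiene
Product: 23 triol (2-OH and 3-OH anti to CH3-10; 15-OH)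
Conditions: camphor-10-sulfonic acid (0.2 equiv), MeOH, 0 → 23 °C
Reagents that add atoms: none
Why: Acid-catalysed methanolysis removes the primary allylic silyl ether and the isopropylidene acetal in one operation under conditions mild enough for the allylic alcohol and the trisubstituted alkenes.

**Step 16**
Reactants: 23 triol
Product: 24 target 2,15-diacetate
Conditions: Ac2O (2.3 equiv), pyridine, CH2Cl2, 0 °C
Reagents that add atoms: acetic anhydride CC(=O)OC(C)=O
Why: Site-selective acylation should take the primary allylic 15-OH and the equatorial 2-OH and leave the axial 3-OH next to the C4 gem-dimethyl group, and any acyl migration within the cis-diol would also favour the less hindered C2 oxygen.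

**Compound list**
1 | 2,6-dimethyl-1,4-benzoquinone | CC1=CC(=O)C=C(C)C1=O | starting material
2 | 4-methylpenta-1,3-diene | C=CC=C(C)C | starting material
3 | (4aS,8aR)-2,5,5,8a-tetramethyl-4a,5,8,8a-tetrahydronaphthalene-1,4-dione (cis-fused; H-5 syn to CH3-10) | O=C1C(C)=CC(=O)[C@H]2C(C)(C)C=CC[C@@]12C | intermediate
4 | (4aR,8aR)-2,5,5,8a-tetramethyl-4a,5,8,8a-tetrahydronaphthalene-1,4-dione (trans-fused; H-5 anti to CH3-10) | O=C1C(C)=CC(=O)[C@@H]2C(C)(C)C=CC[C@@]12C | intermediate
5 | trans-fused 4-hydroxy-2,5,5,8a-tetramethyl-4a,5,8,8a-tetrahydronaphthalen-1(4H)-one (labdane C6-OH, syn to CH3-10) | O=C1C(C)=C[C@H](O)[C@@H]2C(C)(C)C=CC[C@@]12C | intermediate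
6 | acetate of 5 (labdane C6-OAc, syn to CH3-10) | O=C1C(C)=C[C@H](OC(C)=O)[C@@H]2C(C)(C)C=CC[C@@]12C | intermediate
7 | trans-fused 2,5,5,8a-tetramethyl-4a,5,8,8a-tetrahydronaphthalen-1(2H)-one (C6=C7 and C2=C3; both C8 epimers; not isolated) | O=C1C(C)C=C[C@@H]2C(C)(C)C=CC[C@@]12C | intermediate
8 | trans-fused 2,5,5,8a-tetramethyl-4a,5,8,8a-tetrahydronaphthalen-1(4H)-one (C9 ketone; C7=C8; C2=C3) | O=C1C(C)=CC[C@@H]2C(C)(C)C=CC[C@@]12C | intermediate
9 | 2,3-diol of 8 (both hydroxyls anti to CH3-10; 2-OH equatorial, 3-OH axial) | O=C1C(C)=CC[C@@H]2C(C)(C)[C@@H](O)[C@@H](O)C[C@@]12C | intermediate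
10 | 2,3-O-isopropylidene acetal of 9 | O=C1C(C)=CC[C@@H]2C(C)(C)[C@H]3OC(C)(C)O[C@H]3C[C@@]12C | intermediate
11 | but-3-yn-1-ol | C#CCCO | starting material
12 | 1-[(but-3-yn-1-yloxy)methyl]-4-methoxybenzene | C#CCCOCc1ccc(OC)cc1 | intermediate
13 | (E)-{4-[(4-methoxyphenyl)methoxy]-2-methylbut-1-en-1-yl}dimethylalane (not isolated) | C[Al](C)/C=C(\C)CCOCc1ccc(OC)cc1 | intermediate
14 | lithium butyl{(E)-4-[(4-methoxyphenyl)methoxy]-2-methylbut-1-en-1-yl}dimethylaluminate (not isolated) | [Li+].CCCC[Al-](C)(C)/C=C(\C)CCOCc1ccc(OC)cc1 | intermediate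
15 | (E)-5-[(4-methoxyphenyl)methoxy]-3-methylpent-2-en-1-ol | OC/C=C(\C)CCOCc1ccc(OC)cc1 | intermediate
16 | tert-butyl{[(E)-5-[(4-methoxyphenyl)methoxy]-3-methylpent-2-en-1-yl]oxy}dimethylsilane | CC(C)(C)[Si](C)(C)OC/C=C(\C)CCOCc1ccc(OC)cc1 | intermediate
17 | (E)-5-[(tert-butyldimethylsilyl)oxy]-3-methylpent-3-en-1-ol | CC(C)(C)[Si](C)(C)OC/C=C(\C)CCO | intermediate
18 | tert-butyl{[(E)-5-iodo-3-methylpent-2-en-1-yl]oxy}dimethylsilane | CC(C)(C)[Si](C)(C)OC/C=C(\C)CCI | intermediate
19 | {(E)-5-[(tert-butyldimethylsilyl)oxy]-3-methylpent-3-en-1-yl}lithium (not isolated) | CC(C)(C)[Si](C)(C)OC/C=C(\C)CC[Li] | intermediate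
20 | lithium alkoxide from addition of 19 to C9 of 10 (C9–O syn, side chain anti to CH3-10; not isolated) | CC(C)(C)[Si](C)(C)OC/C=C(\C)CC[C@@]1(O[Li])C(C)=CC[C@@H]2C(C)(C)[C@H]3OC(C)(C)O[C@H]3C[C@@]12C | intermediate
21 | methyl carbonate of the C9 tertiary allylic alcohol (C9–O syn, side chain anti to CH3-10; 2,3-acetonide; 15-OTBS) | CC(C)(C)[Si](C)(C)OC/C=C(\C)CC[C@@]1(OC(=O)OC)C(C)=CC[C@@H]2C(C)(C)[C@H]3OC(C)(C)O[C@H]3C[C@@]12C | intermediate
22 | 15-O-TBS-2,3-O-isopropylidene-labda-7,13E-diene-2,3,15-triol skeleton (H-5 and H-9 anti, side chain syn, 2-O and 3-O anti to CH3-10) | CC(C)(C)[Si](C)(C)OC/C=C(\C)CC[C@@H]1C(C)=CC[C@@H]2C(C)(C)[C@H]3OC(C)(C)O[C@H]3C[C@@]12C | intermediate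
23 | labda-7,13E-diene-2,3,15-triol with the configuration of the target | OC/C=C(\C)CC[C@@H]1C(C)=CC[C@@H]2C(C)(C)[C@@H](O)[C@@H](O)C[C@@]12C | intermediate
24 | CNP0254679.1, the 2,15-diacetate of 23 | CC(=O)OC/C=C(\C)CC[C@@H]1C(C)=CC[C@@H]2C(C)(C)[C@@H](O)[C@@H](OC(C)=O)C[C@@]12C | target

**Step count**
Total: 16 steps. Longest linear sequence: 11 steps (steps 1–7 and 13–16); the side-chain branch (steps 8–12) joins at step 13.

**Steps most likely to fail**

Step 1. The cycloaddition may be too slow because the Z-methyl group of the diene disfavours the s-cis conformer; the diene may oligomerise under the cationic Lewis acid; an uncatalysed background reaction may erode the enantiomeric purity.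
Fallback: use a more electron-rich diene and remove its activating group afterwards. Starting from 1 and commercial mesityl oxide (CC(=O)C=C(C)C), kinetic enolisation (LiN(i-Pr)2, THF, −78 °C) and O-silylation with i-Pr3SiOSO2CF3 gives 4-methyl-2-[(triisopropylsilyl)oxy]penta-1,3-diene F1. Under the same boron catalyst, F1 should add to 1 with the same orientation (its CH2 terminus is the nucleophilic end of a silyl enol ether) to give the cis-fused cycloadduct bearing a C2 silyl enol ether F2. Treatment with CsF and PhN(SO2CF3)2 in 1,2-dimethoxyethane converts it into the C2 enol triflate F3. Palladium-catalysed formate reduction (Pd(OAc)2, PPh3, Bu3N, HCO2H, DMF) then replaces the triflate by hydrogen and comes back to the route at 3.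

Step 2. The equilibration may stop on the cis side. The trans isomer has a syn-pentane contact between the C10 methyl and one C4 methyl, which the cis isomer can partly avoid while C9 is trigonal, so the advantage seen in simpler angular-methyl adducts may be lost.
Fallback: set C5 in a reduction and remove the C6 oxygen in the same pass. Starting from 3, deprotonation at C5 (its only α-hydrogen) with KN(SiMe3)2 in THF at −78 °C and O-sulfonylation with PhN(SO2CF3)2 gives the cross-conjugated dienyl triflate F4. Palladium-catalysed formate reduction (Pd(OAc)2, PPh3, Bu3N, HCO2H) gives the linear dienone F5 (C5=C6, C7=C8, C9 ketone). Dissolving-metal 1,6-reduction (Li, liquid NH3, THF, t-BuOH, −78 °C, then NH4Cl) should protonate the dienyl anion at C5 axially and anti to the C10 methyl, as in metal–ammonia reductions of related ring-fusion enones, and then protonate the dienolate at C8. This gives 7, which DBU converts into 8, where the sequence rejoins the route; steps 2 to 5 are bypassed.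

Step 14. Ionisation of the hindered tertiary carbonate may be slow; the allyl palladium intermediate may lose a β-hydrogen to give dienes; hydride may be delivered to C7 to give the C8=C9 isomer.
Fallback: replace the hydrogenolysis by a reductive 1,3-transposition. Starting from 10 and 19 as in step 13, but quenching the alkoxide 20 with aqueous NH4Cl, gives the tertiary allylic alcohol F6. Oxidative transposition with pyridinium chlorochromate [C5H5NH][CrO3Cl] (NaOAc, CH2Cl2; Babler–Dauben oxidation) gives the transposed enone F7 (C7 ketone, C8=C9 bearing the side chain). Luche reduction (NaBH4, CeCl3·7H2O, MeOH), with hydride entering anti to the C10 methyl, gives the allylic alcohol F8 (7-OH syn to CH3-10). Mitsunobu displacement with 2-nitrobenzenesulfonylhydrazide (PPh3, diethyl azodicarboxylate, THF, −30 °C) inverts C7 to give the allylic sulfonylhydrazide F9. On warming, F9 loses the sulfinate to give the monoalkyl diazene F10, which expels N2 in a retro-ene step that delivers hydrogen to C9 on the face anti to the C10 methyl and moves the double bond to C7=C8. This comes back to the route at 22.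

**Further compounds**
F1 | step 1 | 4-methyl-2-[(triisopropylsilyl)oxy]penta-1,3-diene | C=C(O[Si](C(C)C)(C(C)C)C(C)C)C=C(C)C
F2 | step 1 | cis-fused cycloadduct of 1 and F1, (4aS,8aR)-2,5,5,8a-tetramethyl-7-[(triisopropylsilyl)oxy]-4a,5,8,8a-tetrahydronaphthalene-1,4-dione | O=C1C(C)=CC(=O)[C@H]2C(C)(C)C=C(O[Si](C(C)C)(C(C)C)C(C)C)C[C@@]12C
F3 | step 1 | C2 enol triflate corresponding to F2 | O=C1C(C)=CC(=O)[C@H]2C(C)(C)C=C(OS(=O)(=O)C(F)(F)F)C[C@@]12C
F4 | step 2 | cross-conjugated dienyl triflate (C5=C6–OTf, C7=C8, C9 ketone, C2=C3) | O=C1C(C)=CC(OS(=O)(=O)C(F)(F)F)=C2C(C)(C)C=CC[C@@]12C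
F5 | step 2 | linear dienone (C5=C6, C7=C8, C9 ketone, C2=C3) | O=C1C(C)=CC=C2C(C)(C)C=CC[C@@]12C
F6 | step 14 | C9 tertiary allylic alcohol (9-OH syn, side chain anti to CH3-10; 2,3-acetonide; 15-OTBS) | CC(C)(C)[Si](C)(C)OC/C=C(\C)CC[C@@]1(O)C(C)=CC[C@@H]2C(C)(C)[C@H]3OC(C)(C)O[C@H]3C[C@@]12C
F7 | step 14 | transposed enone (C7 ketone, C8=C9 bearing the side chain) | CC(C)(C)[Si](C)(C)OC/C=C(\C)CCC1=C(C)C(=O)C[C@@H]2C(C)(C)[C@H]3OC(C)(C)O[C@H]3C[C@@]12C
F8 | step 14 | allylic alcohol (7-OH syn to CH3-10, C8=C9) | CC(C)(C)[Si](C)(C)OC/C=C(\C)CCC1=C(C)[C@H](O)C[C@@H]2C(C)(C)[C@H]3OC(C)(C)O[C@H]3C[C@@]12C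
F9 | step 14 | N-allylic 2-nitrobenzenesulfonylhydrazide (C7–N anti to CH3-10) | CC(C)(C)[Si](C)(C)OC/C=C(\C)CCC1=C(C)[C@@H](N(N)S(=O)(=O)c4ccccc4[N+](=O)[O-])C[C@@H]2C(C)(C)[C@H]3OC(C)(C)O[C@H]3C[C@@]12C
F10 | step 14 | allylic monoalkyl diazene (C7–N=NH anti to CH3-10) | CC(C)(C)[Si](C)(C)OC/C=C(\C)CCC1=C(C)[C@@H](N=N)C[C@@H]2C(C)(C)[C@H]3OC(C)(C)O[C@H]3C[C@@]12C
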